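## Structural features

The target is a flavanone: benzene ring A is fused through C4a and C8a to the dihydropyranone ring C (O1, C2, C3, C4=O), and C2 carries the 4-hydroxyphenyl ring B. Ring A is fully substituted (C5–OH, C6–CH3, C7–OH, C8–prenyl between the two fusion atoms), so no aromatic C–H remains for late correction and O1 must be told apart from O5 and O7. The only stereocentre is C2 (S); it has no neighbouring stereocentre and must be set by reagent control. It is benzylic, bears O1 and lies β to the C4 carbonyl. This centre is fragile: base can open ring C by β-elimination of the O1 phenoxide to the 2'-hydroxychalcone, and the electron-rich ring B makes the C2–O bond prone to ionisation in acid. The prenyl olefin rules out hydrogenolysis and strong electrophiles, and in acid it can add the neighbouring C7 hydroxyl. The real difficulty is therefore twofold: a hexasubstituted ring A with three differentiated oxygens, and closure of ring C without exposing C2 to a β-aryloxy ketone under base. The key step exploits the fact that O1 sits on an aromatic carbon: with a triflate on C8a and a preformed (S)-hydroxyl on C2, the O1–C8a bond is made at palladium while C4 is still a protected carbinol.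

## Logic of the disconnections

22 ⇒ 21. The three phenolic O–H bonds are traced back to O–CH2OCH3 acetals. The phenols must be masked through enolate, hydride and palladium chemistry, and the mask must come off without hydrogen or strong Lewis acid. The demand on the forward step is an acid mild enough to spare the prenyl olefin and C2.

21 ⇒ 20 ⇒ 19. The C4 carbonyl is taken back to a carbinol and then to its silyl ether. This removes the β-aryloxy ketone, and with it the β-elimination and retro-aldol pathways, from every step that uses base. The C4 configuration is irrelevant. The demand is a neutral oxidation that tolerates the olefin, and a desilylation that precedes the ketone.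

19 ⇒ 18. The O1–C8a bond is cut. Ring C opens to an acyclic chain on an aryl triflate, and the stereocentre becomes a plain secondary benzylic alcohol whose C–O bond is already in place. The demand is that C–O reductive elimination beats β-hydride elimination, that the triflate survives the base, and that only one hydroxyl is free.

18 ⇒ 17. The C2–H bond is cut, which leads to the aryl ketone. The stereocentre is thus set by a catalytic reduction of a ketone flanked by an aryl group and a CH2 group. The demand is catalyst control of the carbonyl face regardless of the remote C4 centre.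

17 ⇒ 16 ⇒ 13 + 15. The O–Si bond and then the C3–C4 bond are cut (aldol). This splits the molecule into two aromatic halves of similar size and makes the route convergent. The demand is enolate addition to a hindered aldehyde without attack on the sulfonate, and a cold quench so that the aldolate neither reverts nor picks up the triflyl group.

15 ⇒ 14. The acetal O–C bond of ring B is cut. The only gain is a single enolisable site in the aldol; the demand is trivial.

13 ⇒ 12 ⇒ 10. The S–O bond of the triflate and then the C4a–CHO bond are cut. The free phenol that will become O1 directs the formyl group to its ortho carbon, which is the last open ring position. The demand is an ortho-formylation that tolerates acetals and a triflyl donor that does not activate them.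

10 ⇒ 8 ⇒ 7 ⇒ 4 + 5. The C8–CH2 bond is traced by a [3,3] shift to an O–C bond, the alkene to an alkyne, and the ether to a phenol plus a tertiary propargylic alcohol. Direct C-prenylation of a phenol is unselective, whereas the sigmatropic shift delivers carbon ortho to the very oxygen that becomes O1. In 8 both ortho positions are equivalent and the para position is blocked. The demand is a clean semi-hydrogenation and a rearrangement at moderate temperature.

4 ⇒ 2 ⇒ 1. The C–O bond at the future C8a is cut back to C–H, and the two acetals to phenols. In 2 only the C–H para to the methyl group has no ortho neighbour, so a sterically governed borylation and oxidation puts the third oxygen there as a free phenol. O1 is thus differentiated from O5 and O7 by the order of events. The demand is steric control in the C–H borylation.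

## Other disconnections considered

Alternative 1: The cut runs through ring A itself (C8a–C8, C7–C6, C8a–C4a) and leads to the cyclobutenone A2 and the prenyl-bearing siloxyalkyne A3.
- Forward step: heating opens A2 to a vinylketene, which adds to the triple bond of A3 in a [2+2] sense. The new cyclobutenone opens again, and the dienylketene closes by 6π electrocyclisation and tautomerises to the phenol A1 (benzannulation).
- In its favour: one reagent-free step fixes prenyl, methyl and three different oxygens by mechanism. O1 arrives free. No propargylation, semi-hydrogenation and rearrangement sequence is needed for the prenyl group, and on that count the alternative is the better plan. In regiochemical certainty it is the equal of the chosen plan, which relies on the mirror symmetry of 2 and 8.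
- Against it here: A2 and A3 each need a multistep preparation. A3 is a skipped enyne that may isomerise at the temperature of the cascade. The ethyl ether on O5 would need a boron or aluminium halide for removal, in the presence of the prenyl olefin, a free 7-OH and C2.
- Comparison: A1 solves only ring A. It would still have to be formylated, triflated and taken through the same aldol, reduction and etherification, so the C2 problem is untouched. Mechanistically the pericyclic cascade is the more convergent construction. In step count the two are about level up to the stage of 10, and the chosen plan has the safer deprotection.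

Alternative 2: The cut is C4–C4a, with the C2–O1 ether already present in the acid A5.
- Forward step: (CF3CO)2O converts A5 into a mixed anhydride that acylates the arene ortho to the ether oxygen (intramolecular Friedel–Crafts acylation), giving the flavanone A4.
- In its favour: C4 is formed directly as the ketone, so the silylation, desilylation and oxidation of the chosen plan are not needed; here the alternative is the better. The aryloxy ring of A5 has a mirror plane, so the regiochemistry is as secure as in the chosen plan. Acylation of an activated trioxygenated ring is densely precedented and needs no transition metal; on precedent for the ring closure the alternative is at least the equal.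
- Against it here: the C2–O bond must be made at the stereocentre, in practice by an inverting substitution at an electron-rich benzylic carbon, where ionisation and elimination threaten the configuration. In the acidic acylation medium A5 can lose its aryloxy group by ionisation or β-elimination. A4 has no prenyl group, and its benzyl ethers can only be removed by hydrogenolysis before the olefin is introduced. The prenyl group must then come in through O7 by propargylation, semi-hydrogenation and Claisen rearrangement on the free flavanone, with base acting on a β-aryloxy ketone.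
- Comparison: to the flavanone core the alternative is shorter. Counted to the target it is of similar length, and it exposes the finished C2 centre to acid and base over a long stretch. The chosen plan sets C2 by reduction, never breaks its C–O bond, and has the ketone only in the last two steps.

Alternative 3: The cut is the C4a–C5 bond of ring A. Ring C and C2 are already present in the dihydropyranone A7, whose C8a carries the chain CH(prenyl)–CO–CH(CH3)–CO2CH3.
- Forward step: Mg(OMe)2 forms the chelated extended enolate, C4a attacks the ester carbonyl in a six-membered Claisen condensation, methoxide leaves, and enolisation gives the phloroglucinol ring of A6.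
- In its favour: ring A appears with methyl, prenyl and both free hydroxyls in one step, no ring-A protecting group is needed, and A6 is one acetal hydrolysis from the target. In protecting-group economy and in the length of the endgame this is the best of the plans. The stereocentre could be set early by a catalytic asymmetric hetero-Diels–Alder reaction of an aromatic aldehyde, which is the equal in reliability of the transfer hydrogenation used here.
- Against it here: A7 is a tricarbonyl chain on a base-sensitive heterocycle, and its assembly requires several steps of uncertain C- versus O-selectivity. Under the condensation conditions the O1–C2 bond of A7 can open by β-elimination, and A6 can open to its chalcone; either would cost the (S) configuration. The enolate also has other outlets (O-acylation, retro-Claisen cleavage by methoxide).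
- Comparison: if the condensation behaved as drawn, the alternative would be shorter than the chosen plan. Its risk is concentrated in one step without close analogy on a chiral 2-aryl-dihydropyranone, whereas every step of the chosen plan has a near precedent.

Key step: step 12

Remark: C4 is carried as both epimers from 16 to 20, because step 14 erases it; these compounds are drawn without a descriptor at C4.
Remark: ring A is entered from 2-methylresorcinol, because an entry from a 3,5-dihydroxy-4-methylbenzoate ester would need a two-step-longer degradation of the ester carbon to the phenol by a Dakin-type oxidation that is unreliable on a ring without ortho or para donors.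

## Route

Step 1
Reactants: 1 2-methylbenzene-1,3-diol (2-methylresorcinol)
Product: 2 1,3-bis(methoxymethoxy)-2-methylbenzene
Conditions: MOMCl, iPr2NEt, CH2Cl2, 0 °C to rt
Reagents that add atoms: chloromethyl methyl ether, COCCl
Why: Williamson-type O-alkylation of both phenols by the reactive α-chloro ether; the acetal ethers withstand every basic, organometallic and reductive step that follows and are removed only at the end.

Step 2
Reactants: 2 1,3-bis(methoxymethoxy)-2-methylbenzene
Product: 4 3,5-bis(methoxymethoxy)-4-methylphenol, via arylboronic pinacol ester 3 (not isolated)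
Conditions: [Ir(OMe)(cod)]2 (cat.), 4,4'-di-tert-butyl-2,2'-bipyridine, B2pin2, THF, 80 °C; then NaOH, H2O2, THF/H2O, 0 °C to rt
Reagents that add atoms: bis(pinacolato)diboron, CC1(C)OB(OC1(C)C)B1OC(C)(C)C(C)(C)O1 (boron of intermediate 3 only); hydrogen peroxide, OO
Why: Iridium-catalysed aromatic C–H borylation is governed by sterics, and in 2 the only C–H without an ortho substituent is the one para to the methyl group; oxidation of the C–B bond by hydroperoxide (1,2-aryl shift to oxygen) then gives the phenol that becomes O1, already distinguished from the two protected oxygens.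

Step 3
Reactants: 4 3,5-bis(methoxymethoxy)-4-methylphenol; 5 2-methylbut-3-yn-2-ol
Product: 7 1,3-bis(methoxymethoxy)-2-methyl-5-[(2-methylbut-3-yn-2-yl)oxy]benzene, via propargylic trifluoroacetate 6 (not isolated)
Conditions: 5, (CF3CO)2O, DBU, MeCN, 0 °C; then 4, DBU, CuCl2·2H2O (cat.), MeCN, 0 °C
Reagents that add atoms: trifluoroacetic anhydride, O=C(OC(=O)C(F)(F)F)C(F)(F)F (trifluoroacetyl group of intermediate 6 only; every atom of 7 comes from 4 and 5)
Why: Copper-catalysed propargylic etherification: the tertiary trifluoroacetate ionises through a copper acetylide to an allenylidene-type electrophile that the phenoxide captures at the tertiary carbon, which gives the hindered aryl tert-propargyl ether under mild base where a direct SN2 reaction would fail.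

Step 4
Reactants: 7 1,3-bis(methoxymethoxy)-2-methyl-5-[(2-methylbut-3-yn-2-yl)oxy]benzene
Product: 8 1,3-bis(methoxymethoxy)-2-methyl-5-[(2-methylbut-3-en-2-yl)oxy]benzene
Conditions: H2 (1 atm), Pd/CaCO3 poisoned with Pb(OAc)2, quinoline, EtOAc, rt
Reagents that add atoms: none
Why: Lindlar semi-hydrogenation: the terminal alkyne binds the poisoned palladium surface far more strongly than the alkene that forms, so uptake should stop after one equivalent of H2; the aryl and acetal ethers are inert.

Step 5
Reactants: 8 1,3-bis(methoxymethoxy)-2-methyl-5-[(2-methylbut-3-en-2-yl)oxy]benzene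
Product: 10 3,5-bis(methoxymethoxy)-4-methyl-2-(3-methylbut-2-en-1-yl)phenol, via ortho-dienone 9 (not isolated)
Conditions: PhNEt2, 130 °C
Reagents that add atoms: none
Why: Aromatic Claisen rearrangement ([3,3]-sigmatropic shift through a chair transition state): the gem-dimethyl carbon leaves oxygen and the vinyl terminus bonds to the ring, so the 1,1-dimethylallyl ether is delivered as a prenyl group; the two ortho positions of 8 are equivalent, the para position is blocked by methyl, and dienone 9 tautomerises to the phenol.

Step 6
Reactants: 10 3,5-bis(methoxymethoxy)-4-methyl-2-(3-methylbut-2-en-1-yl)phenol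
Product: 12 2-hydroxy-4,6-bis(methoxymethoxy)-5-methyl-3-(3-methylbut-2-en-1-yl)benzaldehyde, via salicyl alcohol 11 (not isolated)
Conditions: MgCl2, Et3N, (CH2O)n, MeCN, reflux
Reagents that add atoms: formaldehyde (from paraformaldehyde), C=O
Why: Casnati–Skattebøl ortho-formylation: the magnesium phenoxide binds formaldehyde and delivers it to the only unsubstituted ring carbon, which lies ortho to the phenoxide, and the salicyl alkoxide 11 is oxidised to the aldehyde by hydride transfer to a second formaldehyde; the amine-buffered medium should leave the acetals untouched.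

Step 7
Reactants: 12 2-hydroxy-4,6-bis(methoxymethoxy)-5-methyl-3-(3-methylbut-2-en-1-yl)benzaldehyde
Product: 13 2-formyl-3,5-bis(methoxymethoxy)-4-methyl-6-(3-methylbut-2-en-1-yl)phenyl trifluoromethanesulfonate
Conditions: PhNTf2, Cs2CO3, DMF, 0 °C to rt
Reagents that add atoms: N-phenylbis(trifluoromethanesulfonimide), O=S(=O)(N(c1ccccc1)S(=O)(=O)C(F)(F)F)C(F)(F)F
Why: O-Sulfonylation of the caesium phenoxide with a mild triflyl donor; the imide is chosen over (CF3SO2)2O because it cannot activate the acetal ethers, and the aldehyde has no α-hydrogen to be affected by carbonate.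

Step 8
Reactants: 14 4'-hydroxyacetophenone
Product: 15 1-[4-(methoxymethoxy)phenyl]ethan-1-one
Conditions: MOMCl, iPr2NEt, CH2Cl2, 0 °C to rt
Reagents that add atoms: chloromethyl methyl ether, COCCl
Why: Williamson-type O-alkylation of the acidic para-acyl phenol; masking it leaves the methyl ketone as the single site of deprotonation in the aldol step.

Step 9
Reactants: 15 1-[4-(methoxymethoxy)phenyl]ethan-1-one; 13 2-formyl-3,5-bis(methoxymethoxy)-4-methyl-6-(3-methylbut-2-en-1-yl)phenyl trifluoromethanesulfonate
Product: 16 2-{1-hydroxy-3-[4-(methoxymethoxy)phenyl]-3-oxopropyl}-3,5-bis(methoxymethoxy)-4-methyl-6-(3-methylbut-2-en-1-yl)phenyl trifluoromethanesulfonate (racemic)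
Conditions: 15, LiN(iPr)2, THF, –78 °C; then 13, –78 °C; AcOH quench at –78 °C
Reagents that add atoms: none
Why: Directed crossed aldol addition: the preformed lithium enolate of 15 adds to the non-enolisable, triflate-activated aldehyde much faster than it can attack the sulfonate, and the cold acidic quench prevents retro-aldol reversal; the new C4 carbinol centre forms as a racemate, which is harmless because step 14 removes it.

Step 10
Reactants: 16 2-{1-hydroxy-3-[4-(methoxymethoxy)phenyl]-3-oxopropyl}-3,5-bis(methoxymethoxy)-4-methyl-6-(3-methylbut-2-en-1-yl)phenyl trifluoromethanesulfonate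
Product: 17 2-{1-[(tert-butyldimethylsilyl)oxy]-3-[4-(methoxymethoxy)phenyl]-3-oxopropyl}-3,5-bis(methoxymethoxy)-4-methyl-6-(3-methylbut-2-en-1-yl)phenyl trifluoromethanesulfonate (racemic)
Conditions: TBSOTf, 2,6-lutidine, CH2Cl2, –78 to –40 °C
Reagents that add atoms: tert-butyldimethylsilyl trifluoromethanesulfonate, CC(C)(C)[Si](C)(C)OS(=O)(=O)C(F)(F)F
Why: Silylation of the hindered benzylic carbinol with a silyl triflate and a hindered pyridine base; the cold, non-nucleophilic conditions avoid retro-aldol and β-elimination, and with 2,6-lutidine at low temperature the aryl acetals should not be activated.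

Step 11
Reactants: 17 2-{1-[(tert-butyldimethylsilyl)oxy]-3-[4-(methoxymethoxy)phenyl]-3-oxopropyl}-3,5-bis(methoxymethoxy)-4-methyl-6-(3-methylbut-2-en-1-yl)phenyl trifluoromethanesulfonate
Product: 18 2-{(3S)-1-[(tert-butyldimethylsilyl)oxy]-3-hydroxy-3-[4-(methoxymethoxy)phenyl]propyl}-3,5-bis(methoxymethoxy)-4-methyl-6-(3-methylbut-2-en-1-yl)phenyl trifluoromethanesulfonate (both C1 epimers of the propyl chain)
Conditions: RuCl(p-cymene)[(S,S)-TsDPEN] (cat.), HCO2H/Et3N (5:2), DMF, 40 °C
Reagents that add atoms: none
Why: Noyori asymmetric transfer hydrogenation: the ruthenium hydride and its N–H ligand transfer H− and H+ to the carbonyl in an outer-sphere six-membered transition state in which ring B is held by a CH/π contact with the η6-arene, so the (S,S)-catalyst should give the (S)-carbinol as it does with acetophenone; control comes from the catalyst, the racemic silyloxy centre is too remote to direct, and the triflate, olefin and silyl ether are inert to formate and amine.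

Step 12
Reactants: 18 2-{(3S)-1-[(tert-butyldimethylsilyl)oxy]-3-hydroxy-3-[4-(methoxymethoxy)phenyl]propyl}-3,5-bis(methoxymethoxy)-4-methyl-6-(3-methylbut-2-en-1-yl)phenyl trifluoromethanesulfonate
Product: 19 tert-butyl{[(2S)-5,7-bis(methoxymethoxy)-2-[4-(methoxymethoxy)phenyl]-6-methyl-8-(3-methylbut-2-en-1-yl)-3,4-dihydro-2H-chromen-4-yl]oxy}dimethylsilane (both C4 epimers)
Conditions: Pd(OAc)2 (cat.), 2-(di-tert-butylphosphino)-1,1'-binaphthyl (cat.), Cs2CO3, toluene, 80 °C
Reagents that add atoms: none
Why: Intramolecular Buchwald–Hartwig-type aryl etherification: divalent palladium is reduced in situ to a zerovalent monophosphine complex, which inserts into the C8a–O bond of the triflate; Cs2CO3 deprotonates the palladium-bound C2 hydroxyl to give a seven-membered aryl(alkoxo)palladacycle, and C–O reductive elimination forms O1–C8a and returns zerovalent palladium. The closest known reaction type is the palladium-catalysed cyclisation of 3-(2-halo- or 2-sulfonyloxyaryl)propanols bearing a secondary carbinol to chromans with di-tert-butylbiarylphosphine ligands. Ring C closes as a six-membered ring by attack of the tethered oxygen on the metal-bound aryl carbon, formally a 6-exo closure in which the breaking C8a–Pd bond lies outside the new ring. No stereocentre is created: C2 keeps its (S) configuration because only its O–H bond is broken, and the two C4 epimers of 18 give the two C4 epimers of 19. The step needs C–O reductive elimination to beat β-hydride elimination from the benzylic alkoxide, which would oxidise C2 and reduce the arene; the bulky, electron-rich ligand enforces a low-coordinate intermediate from which reductive elimination is fast, and the six-membered product geometry helps. It also needs oxidative addition to outrun base-induced S–O cleavage of the triflate, which is favoured by the two meta oxygen substituents that make C8a electron-poor by induction and by the use of an insoluble carbonate in toluene. Only one hydroxyl can bind palladium because O4 is silylated, and insertion of the neighbouring prenyl olefin would need a four-membered ring and should not compete.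

Step 13
Reactants: 19 tert-butyl{[(2S)-5,7-bis(methoxymethoxy)-2-[4-(methoxymethoxy)phenyl]-6-methyl-8-(3-methylbut-2-en-1-yl)-3,4-dihydro-2H-chromen-4-yl]oxy}dimethylsilane
Product: 20 (2S)-5,7-bis(methoxymethoxy)-2-[4-(methoxymethoxy)phenyl]-6-methyl-8-(3-methylbut-2-en-1-yl)-3,4-dihydro-2H-chromen-4-ol (both C4 epimers)
Conditions: Bu4NF, THF, rt
Reagents that add atoms: none
Why: Fluoride-induced cleavage of the Si–O bond, driven by the strong Si–F bond; no ketone is present yet, so the basic fluoride cannot open ring C.

Step 14
Reactants: 20 (2S)-5,7-bis(methoxymethoxy)-2-[4-(methoxymethoxy)phenyl]-6-methyl-8-(3-methylbut-2-en-1-yl)-3,4-dihydro-2H-chromen-4-ol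
Product: 21 (2S)-5,7-bis(methoxymethoxy)-2-[4-(methoxymethoxy)phenyl]-6-methyl-8-(3-methylbut-2-en-1-yl)-2,3-dihydro-4H-chromen-4-one
Conditions: Dess–Martin periodinane, NaHCO3, CH2Cl2, 0 °C to rt
Reagents that add atoms: none
Why: Dess–Martin oxidation of the secondary benzylic alcohol by ligand exchange at iodine and internal proton abstraction; both C4 epimers converge on one ketone, and the buffered, non-basic conditions spare the prenyl olefin, the acetals and the now base-sensitive C2 centre.

Step 15
Reactants: 21 (2S)-5,7-bis(methoxymethoxy)-2-[4-(methoxymethoxy)phenyl]-6-methyl-8-(3-methylbut-2-en-1-yl)-2,3-dihydro-4H-chromen-4-one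
Product: 22 (2S)-5,7-dihydroxy-2-(4-hydroxyphenyl)-6-methyl-8-(3-methylbut-2-en-1-yl)-2,3-dihydro-4H-chromen-4-one (6-methyl-8-prenylnaringenin)
Conditions: HCl (3 M aq.), MeOH, 40 °C
Reagents that add atoms: none
Why: Acid-catalysed methanolysis of the three aryl methoxymethyl acetals through oxocarbenium ions that methanol traps; the C5 acetal peri to the carbonyl should go first, and dilute acid at moderate temperature should leave the prenyl olefin and the C2–O bond intact.

## Compound list

1 | 2-methylbenzene-1,3-diol | Cc1c(O)cccc1O | starting material
2 | 1,3-bis(methoxymethoxy)-2-methylbenzene | Cc1c(OCOC)cccc1OCOC | intermediate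
3 | 2-[3,5-bis(methoxymethoxy)-4-methylphenyl]-4,4,5,5-tetramethyl-1,3,2-dioxaborolane | Cc1c(OCOC)cc(B2OC(C)(C)C(C)(C)O2)cc1OCOC | intermediate (not isolated)
4 | 3,5-bis(methoxymethoxy)-4-methylphenol | Cc1c(OCOC)cc(O)cc1OCOC | intermediate
5 | 2-methylbut-3-yn-2-ol | CC(C)(O)C#C | starting material
6 | 2-methylbut-3-yn-2-yl trifluoroacetate | C#CC(C)(C)OC(=O)C(F)(F)F | intermediate (not isolated)
7 | 1,3-bis(methoxymethoxy)-2-methyl-5-[(2-methylbut-3-yn-2-yl)oxy]benzene | Cc1c(OCOC)cc(OC(C)(C)C#C)cc1OCOC | intermediate
8 | 1,3-bis(methoxymethoxy)-2-methyl-5-[(2-methylbut-3-en-2-yl)oxy]benzene | Cc1c(OCOC)cc(OC(C)(C)C=C)cc1OCOC | intermediate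
9 | 3,5-bis(methoxymethoxy)-4-methyl-6-(3-methylbut-2-en-1-yl)cyclohexa-2,4-dien-1-one (racemic) | CC1=C(OCOC)C(CC=C(C)C)C(=O)C=C1OCOC | intermediate (not isolated)
10 | 3,5-bis(methoxymethoxy)-4-methyl-2-(3-methylbut-2-en-1-yl)phenol | Cc1c(OCOC)cc(O)c(CC=C(C)C)c1OCOC | intermediate
11 | 2-(hydroxymethyl)-3,5-bis(methoxymethoxy)-4-methyl-6-(3-methylbut-2-en-1-yl)phenol | Cc1c(OCOC)c(CO)c(O)c(CC=C(C)C)c1OCOC | intermediate (not isolated)
12 | 2-hydroxy-4,6-bis(methoxymethoxy)-5-methyl-3-(3-methylbut-2-en-1-yl)benzaldehyde | Cc1c(OCOC)c(C=O)c(O)c(CC=C(C)C)c1OCOC | intermediate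
13 | 2-formyl-3,5-bis(methoxymethoxy)-4-methyl-6-(3-methylbut-2-en-1-yl)phenyl trifluoromethanesulfonate | Cc1c(OCOC)c(C=O)c(OS(=O)(=O)C(F)(F)F)c(CC=C(C)C)c1OCOC | intermediate
14 | 4'-hydroxyacetophenone | CC(=O)c1ccc(O)cc1 | starting material
15 | 1-[4-(methoxymethoxy)phenyl]ethan-1-one | CC(=O)c1ccc(OCOC)cc1 | intermediate
16 | 2-{1-hydroxy-3-[4-(methoxymethoxy)phenyl]-3-oxopropyl}-3,5-bis(methoxymethoxy)-4-methyl-6-(3-methylbut-2-en-1-yl)phenyl trifluoromethanesulfonate (racemic) | CC(C)=CCc1c(OCOC)c(C)c(OCOC)c(C(O)CC(=O)c2ccc(OCOC)cc2)c1OS(=O)(=O)C(F)(F)F | intermediate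
17 | 2-{1-[(tert-butyldimethylsilyl)oxy]-3-[4-(methoxymethoxy)phenyl]-3-oxopropyl}-3,5-bis(methoxymethoxy)-4-methyl-6-(3-methylbut-2-en-1-yl)phenyl trifluoromethanesulfonate (racemic) | CC(C)=CCc1c(OCOC)c(C)c(OCOC)c(C(O[Si](C)(C)C(C)(C)C)CC(=O)c2ccc(OCOC)cc2)c1OS(=O)(=O)C(F)(F)F | intermediate
18 | 2-{(3S)-1-[(tert-butyldimethylsilyl)oxy]-3-hydroxy-3-[4-(methoxymethoxy)phenyl]propyl}-3,5-bis(methoxymethoxy)-4-methyl-6-(3-methylbut-2-en-1-yl)phenyl trifluoromethanesulfonate (silyloxy carbon as both epimers) | CC(C)=CCc1c(OCOC)c(C)c(OCOC)c(C(O[Si](C)(C)C(C)(C)C)C[C@H](O)c2ccc(OCOC)cc2)c1OS(=O)(=O)C(F)(F)F | intermediate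
19 | tert-butyl{[(2S)-5,7-bis(methoxymethoxy)-2-[4-(methoxymethoxy)phenyl]-6-methyl-8-(3-methylbut-2-en-1-yl)-3,4-dihydro-2H-chromen-4-yl]oxy}dimethylsilane (C4 epimers) | CC(C)=CCc1c(OCOC)c(C)c(OCOC)c2c1O[C@H](c1ccc(OCOC)cc1)CC2O[Si](C)(C)C(C)(C)C | intermediate
20 | (2S)-5,7-bis(methoxymethoxy)-2-[4-(methoxymethoxy)phenyl]-6-methyl-8-(3-methylbut-2-en-1-yl)-3,4-dihydro-2H-chromen-4-ol (C4 epimers) | CC(C)=CCc1c(OCOC)c(C)c(OCOC)c2c1O[C@H](c1ccc(OCOC)cc1)CC2O | intermediate
21 | (2S)-5,7-bis(methoxymethoxy)-2-[4-(methoxymethoxy)phenyl]-6-methyl-8-(3-methylbut-2-en-1-yl)-2,3-dihydro-4H-chromen-4-one | CC(C)=CCc1c(OCOC)c(C)c(OCOC)c2c1O[C@H](c1ccc(OCOC)cc1)CC2=O | intermediate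
22 | (2S)-5,7-dihydroxy-2-(4-hydroxyphenyl)-6-methyl-8-(3-methylbut-2-en-1-yl)-2,3-dihydro-4H-chromen-4-one (6-methyl-8-prenylnaringenin) | CC(C)=CCc1c(O)c(C)c(O)c2c1O[C@H](c1ccc(O)cc1)CC2=O | target

## Step count and least certain steps

Total: 15 steps. Longest linear sequence: 14 steps (1 to 22 through steps 1–7 and 9–15); the side branch 14 to 15 is one step.

Step 12 (key step). Three processes are the most likely to go wrong.
- β-Hydride elimination from the palladium-bound benzylic alkoxide, which would oxidise C2 and reduce the aryl–palladium bond.
- Cleavage of the S–O bond of the triflate by carbonate or alkoxide, because oxidative addition at a carbon with two ortho substituents is slow.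
- Base-induced 1,5-migration of the silyl group from O4 to O2, which would take the free hydroxyl away from the reacting position.

Fallback (sets out from 17, returns at 19): 17 is reduced with the enantiomeric catalyst RuCl(p-cymene)[(R,R)-TsDPEN] and HCO2H/Et3N to the (R)-carbinol aryl triflate F1. The aryl triflate is cleaved with Et4NOH in dioxane/water at rt to the (R)-carbinol phenol F2. PPh3 and DIAD in THF at 0 °C then close ring C by Mitsunobu displacement of the activated C2 hydroxyl by the C8a phenol with inversion, which should give 19 with the (2S) configuration. This makes the O1–C2 bond and uses no metal; its own weak point is partial ionisation at the electron-rich benzylic carbon.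

Step 9. The lithium aldolate sits next to the aryl triflate. On warming, reversal of the aldol addition or transfer of the triflyl group from the aryl oxygen to the aldolate oxygen can set in, and the enolate can also attack sulfur.

Fallback (sets out from 15 and 13, returns at 16): 15 is converted with LiN(iPr)2 and Me3SiCl (THF, –78 °C) into the trimethylsilyl enol ether F3. F3 is added to 13 with BF3·OEt2 in CH2Cl2 at –78 °C (Mukaiyama aldol), and work-up with aqueous NaHCO3 gives 16. No basic aldolate is present at any time.

Step 11. Hydride transfer to a hindered, electron-rich aryl ketone may be slow. One C4 epimer may be mismatched with the catalyst, which would mean weaker facial control and partial loss of enantiomeric purity at C2. Amine-induced β-elimination of the silyloxy group is a further risk.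

Fallback (sets out from 13, returns at 18): C2 is made by enantioselective aryl transfer instead of reduction.
- 13 is treated with the lithium enolate of ethyl acetate (LiN(iPr)2, EtOAc, THF, –78 °C) to give the β-hydroxy ester F4.
- TBSOTf and 2,6-lutidine give the silyl ether ester F5.
- i-Bu2AlH in CH2Cl2 at –78 °C gives the β-silyloxy aldehyde F6.
- An arylzinc reagent made from [4-(methoxymethoxy)phenyl]boronic acid and Et2Zn is added to F6 under a chiral β-amino alcohol catalyst to give 18. The ligand enantiomer is the one that delivers the aryl group to the face giving the (S)-carbinol.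

Step 15. Acid may add the 7-hydroxyl to the prenyl olefin or hydrate the olefin. Acid-promoted opening of ring C would epimerise C2.

Fallback (sets out from 21, returns at 22): Me3SiOTf and 2,2'-bipyridyl in MeCN at 0 °C to rt exchange the three aryl acetals for silyl ethers, giving the tris(trimethylsilyl) ether F7. F7 is hydrolysed with water at neutral pH to 22. The protecting groups are thus removed by silyl exchange, and no Brønsted acid meets the olefin.

## Further compounds

F1 | step 12 | 2-{(3R)-1-[(tert-butyldimethylsilyl)oxy]-3-hydroxy-3-[4-(methoxymethoxy)phenyl]propyl}-3,5-bis(methoxymethoxy)-4-methyl-6-(3-methylbut-2-en-1-yl)phenyl trifluoromethanesulfonate | CC(C)=CCc1c(OCOC)c(C)c(OCOC)c(C(O[Si](C)(C)C(C)(C)C)C[C@@H](O)c2ccc(OCOC)cc2)c1OS(=O)(=O)C(F)(F)F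
F2 | step 12 | 2-{(3R)-1-[(tert-butyldimethylsilyl)oxy]-3-hydroxy-3-[4-(methoxymethoxy)phenyl]propyl}-3,5-bis(methoxymethoxy)-4-methyl-6-(3-methylbut-2-en-1-yl)phenol | CC(C)=CCc1c(OCOC)c(C)c(OCOC)c(C(O[Si](C)(C)C(C)(C)C)C[C@@H](O)c2ccc(OCOC)cc2)c1O
F3 | step 9 | trimethyl({1-[4-(methoxymethoxy)phenyl]ethenyl}oxy)silane | C=C(O[Si](C)(C)C)c1ccc(OCOC)cc1
F4 | step 11 | ethyl 3-hydroxy-3-[2,4-bis(methoxymethoxy)-3-methyl-5-(3-methylbut-2-en-1-yl)-6-(trifluoromethanesulfonyloxy)phenyl]propanoate (racemic) | CCOC(=O)CC(O)c1c(OCOC)c(C)c(OCOC)c(CC=C(C)C)c1OS(=O)(=O)C(F)(F)F
F5 | step 11 | ethyl 3-[(tert-butyldimethylsilyl)oxy]-3-[2,4-bis(methoxymethoxy)-3-methyl-5-(3-methylbut-2-en-1-yl)-6-(trifluoromethanesulfonyloxy)phenyl]propanoate (racemic) | CCOC(=O)CC(O[Si](C)(C)C(C)(C)C)c1c(OCOC)c(C)c(OCOC)c(CC=C(C)C)c1OS(=O)(=O)C(F)(F)F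
F6 | step 11 | 2-{1-[(tert-butyldimethylsilyl)oxy]-3-oxopropyl}-3,5-bis(methoxymethoxy)-4-methyl-6-(3-methylbut-2-en-1-yl)phenyl trifluoromethanesulfonate (racemic) | O=CCC(O[Si](C)(C)C(C)(C)C)c1c(OCOC)c(C)c(OCOC)c(CC=C(C)C)c1OS(=O)(=O)C(F)(F)F
F7 | step 15 | (2S)-6-methyl-8-(3-methylbut-2-en-1-yl)-5,7-bis[(trimethylsilyl)oxy]-2-{4-[(trimethylsilyl)oxy]phenyl}-2,3-dihydro-4H-chromen-4-one | CC(C)=CCc1c(O[Si](C)(C)C)c(C)c(O[Si](C)(C)C)c2c1O[C@H](c1ccc(O[Si](C)(C)C)cc1)CC2=O
A1 | alternative 1 | 5-ethoxy-4-methyl-2-(3-methylbut-2-en-1-yl)-3-[(triisopropylsilyl)oxy]phenol | CCOc1cc(O)c(CC=C(C)C)c(O[Si](C(C)C)(C(C)C)C(C)C)c1C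
A2 | alternative 1 | 3-ethoxy-2-methylcyclobut-2-en-1-one | CCOC1=C(C)C(=O)C1
A3 | alternative 1 | triisopropyl[(5-methylhex-4-en-1-yn-1-yl)oxy]silane | CC(C)=CCC#CO[Si](C(C)C)(C(C)C)C(C)C
A4 | alternative 2 | (2S)-4'-acetoxy-5,7-dibenzyloxy-6-methylflavanone | Cc1c(OCc2ccccc2)cc2c(c1OCc1ccccc1)C(=O)C[C@@H](c1ccc(OC(C)=O)cc1)O2
A5 | alternative 2 | (3S)-3-(4-acetoxyphenyl)-3-[3,5-bis(benzyloxy)-4-methylphenoxy]propanoic acid | Cc1c(OCc2ccccc2)cc(O[C@@H](CC(=O)O)c2ccc(OC(C)=O)cc2)cc1OCc1ccccc1
A6 | alternative 3 | (2S)-4'-(methoxymethoxy)-6-methyl-8-prenylnaringenin | CC(C)=CCc1c(O)c(C)c(O)c2c1O[C@H](c1ccc(OCOC)cc1)CC2=O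
A7 | alternative 3 | methyl 4-{(2S)-2-[4-(methoxymethoxy)phenyl]-4-oxo-3,4-dihydro-2H-pyran-6-yl}-2,7-dimethyl-3-oxooct-6-enoate | COC(=O)C(C)C(=O)C(CC=C(C)C)C1=CC(=O)C[C@@H](c2ccc(OCOC)cc2)O1
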